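**Retrosynthetic overview**

Numbering: the target is named as a tricyclo[5.3.1.0(1,5)]undecane, with C1 the quaternary bridgehead, C5 the ring-fusion CH, C7 the methyl-bearing bridgehead and C11 the bridging ketone; ring A is the six-membered triketone ring (C1, C7–C11), ring B the cyclopentanone (C1, C5, C6, C7, C11), ring C the cyclopentane (C1–C5).
Disconnections: the tertiary C–O bond (Markovnikov hydration of an isopropenyl group); then C1–C5 and C3–C4 together in one oxidative radical cascade; then the C7–prenyl bond (asymmetric dearomatising prenylation), the C1–prenyl bond and the acyl group.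
Ring order: ring A is the phloroglucinol ring, carried through in dearomatised form; ring B closes first (C1–C5) and ring C second (C3–C4), both in the key step.
Enabling feature: in the monocyclic precursor C1 is the CH of a 1,3-diketone (between C10=O and C11=O) and gives an electrophilic radical on one-electron oxidation; the prenyl group on C7 holds its alkene CH (C5) five atoms from C1, and the prenyl group on C1 holds its alkene CH (C3) five atoms from the C4 radical that results.

Key step: step 4

Assumption: the target is treated as the enol tautomer drawn, and since the sense of induction of the Trost ligand on this phenoxide cannot be predicted with certainty, whichever enantiomer of the ligand delivers the (6S) dienone is taken.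

**Route**

Step 1
Reactants: 1 2-methylbenzene-1,3,5-triol (2-methylphloroglucinol)
Product: 2 1-(2,4,6-trihydroxy-3-methylphenyl)-2-methylpropan-1-one
Conditions: isobutyryl chloride (1.1 equiv), AlCl3 (3.5 equiv), PhNO2, 65 °C; aq. HCl
Reagents that add atoms: isobutyryl chloride, CC(C)C(Cl)=O
Why: Friedel–Crafts acylation of a very electron-rich arene whose two free ring positions are equivalent by symmetry, so one ketone should result, and the acyl group deactivates the ring against a second acylation.

Step 2
Reactants: 2 1-(2,4,6-trihydroxy-3-methylphenyl)-2-methylpropan-1-one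
Product: 3 1-[2,4,6-trihydroxy-3-methyl-5-(3-methylbut-2-en-1-yl)phenyl]-2-methylpropan-1-one
Conditions: prenyl bromide (1.0 equiv), 1 M aq. KOH (1.1 equiv), 0 °C
Reagents that add atoms: prenyl bromide (1-bromo-3-methylbut-2-ene), CC(C)=CCBr
Why: C-alkylation of the ambident phenoxide in water, where hydrogen bonding to the oxygens favours attack through carbon; the only unsubstituted ring carbon reacts and re-aromatises, and no stereocentre is formed.

Step 3
Reactants: 3 1-[2,4,6-trihydroxy-3-methyl-5-(3-methylbut-2-en-1-yl)phenyl]-2-methylpropan-1-one
Product: 4 (6S)-3,5-dihydroxy-6-methyl-2,6-bis(3-methylbut-2-en-1-yl)-4-(2-methylpropanoyl)cyclohexa-2,4-dien-1-one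
Conditions: Pd2(dba)3·CHCl3 (2.5 mol %), DACH-phenyl Trost ligand (7.5 mol %, the enantiomer that furnishes (6S)-4), tert-butyl 2-methylbut-3-en-2-yl carbonate (1.05 equiv), toluene, 0 °C to rt
Reagents that add atoms: tert-butyl 2-methylbut-3-en-2-yl carbonate, CC(C)(C)OC(=O)OC(C)(C)C=C
Why: Tsuji–Trost allylic alkylation run as an asymmetric dearomatisation, in which the phenoxide (freed by the tert-butoxide that the carbonate releases) attacks the CH2 end of the prenyl–palladium complex formed by zerovalent palladium; the methyl-bearing ring carbon is less crowded than the prenyl-bearing one, O-allyl products re-ionise, and the chiral pocket of the ligand selects one face of the flat nucleophile and so sets the quaternary stereocentre.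

Step 4
Reactants: 4 (6S)-3,5-dihydroxy-6-methyl-2,6-bis(3-methylbut-2-en-1-yl)-4-(2-methylpropanoyl)cyclohexa-2,4-dien-1-one
Product: 7 (1S,3R,5S,7S)-8-hydroxy-4,4,7-trimethyl-9-(2-methylpropanoyl)-3-(prop-1-en-2-yl)tricyclo[5.3.1.0(1,5)]undec-8-ene-10,11-dione, via bicyclic tertiary radical 5 (not isolated), via tricyclic tertiary radical 6 (not isolated)
Conditions: Mn(OAc)3·2H2O (2.2 equiv), Cu(OAc)2·H2O (0.2 equiv), degassed AcOH (0.01 M), rt
Reagents that add atoms: none
Why: The manganese enolate of 4 is oxidised by trivalent manganese to the electrophilic radical at C1, which joins the alkene CH of the C7 prenyl group (C5) by 5-exo-trig addition, a union of two carbons that are both nucleophilic in the ground state, closing ring B and the bicyclo[3.2.1]octane; the tertiary radical 5 then closes ring C by a second 5-exo-trig addition to the other prenyl group, and divalent copper turns the tertiary radical 6 into the isopropenyl group by oxidative elimination. The closest known reaction type is the Mn(OAc)3/Cu(OAc)2 oxidative free-radical polycyclisation of unsaturated 1,3-dicarbonyl compounds, which has close precedent on dearomatised prenylated acylphloroglucinols. C7 is the only stereocentre of 4 and controls C1, because its three-atom tether can reach the radical carbon from one face only; C5 follows, since only the transition state with the CMe2 end exo (turned away from the C8–C10 enol-diketone bridge) is unhindered and only that isomer can close ring C cis-fused. C3 is decided by chair-like against boat-like closure of ring C, which the framework biases only weakly (the needed isomer has the side chain syn to the C11 ketone and away from the endo hydrogen at C5), so the C3 epimer is expected as a by-product and is to be removed by chromatography. Site selectivity is secured because the acyl-bearing ring carbon is the more stabilised and more crowded radical terminus, and 5-exo against 6-endo closure because both trisubstituted alkenes are attacked at their CH carbon to give tertiary radicals. A low copper loading and high dilution should keep radical 5 from being oxidised before it cyclises.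

Step 5
Reactants: 7 (1S,3R,5S,7S)-8-hydroxy-4,4,7-trimethyl-9-(2-methylpropanoyl)-3-(prop-1-en-2-yl)tricyclo[5.3.1.0(1,5)]undec-8-ene-10,11-dione
Product: 8 (1S,3S,5S,7S)-8-hydroxy-3-(2-hydroxypropan-2-yl)-4,4,7-trimethyl-9-(2-methylpropanoyl)tricyclo[5.3.1.0(1,5)]undec-8-ene-10,11-dione (CNP0267234.1)
Conditions: Co(acac)2 (20 mol %), PhSiH3 (2.5 equiv), O2 (1 atm), THF, rt
Reagents that add atoms: dioxygen, O=O
Why: Mukaiyama hydration, in which a cobalt hydride transfers a hydrogen atom to the CH2 end of the 1,1-disubstituted alkene, the tertiary radical (the same species as 6) is trapped by O2 and the peroxide is reduced to the tertiary alcohol, so Markovnikov selectivity is inherent, no stereocentre is formed and the ketones, the enol and the four existing stereocentres should stay untouched.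

**Compound list**

1 | 2-methylbenzene-1,3,5-triol (2-methylphloroglucinol) | Cc1c(O)cc(O)cc1O | starting material
2 | 1-(2,4,6-trihydroxy-3-methylphenyl)-2-methylpropan-1-one | CC(C)C(=O)c1c(O)cc(O)c(C)c1O | intermediate
3 | 1-[2,4,6-trihydroxy-3-methyl-5-(3-methylbut-2-en-1-yl)phenyl]-2-methylpropan-1-one | CC(C)C(=O)c1c(O)c(CC=C(C)C)c(O)c(C)c1O | intermediate
4 | (6S)-3,5-dihydroxy-6-methyl-2,6-bis(3-methylbut-2-en-1-yl)-4-(2-methylpropanoyl)cyclohexa-2,4-dien-1-one (descriptor for the tautomer drawn) | CC(C)C(=O)C1=C(O)[C@](C)(CC=C(C)C)C(=O)C(CC=C(C)C)=C1O | intermediate
5 | bicyclic tertiary radical: rings A and B closed, 2-propyl radical exo on the ring-fusion CH, second prenyl group on the quaternary bridgehead | CC(C)C(=O)C1=C(O)[C@]2(C)C[C@@H]([C](C)C)[C@](CC=C(C)C)(C1=O)C2=O | intermediate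
6 | tricyclic tertiary radical: skeleton of 7 with a 2-propyl radical in place of the isopropenyl group | CC(C)C(=O)C1=C(O)[C@]2(C)C[C@H]3C(C)(C)[C@@H]([C](C)C)C[C@@]3(C1=O)C2=O | intermediate
7 | (1S,3R,5S,7S)-8-hydroxy-4,4,7-trimethyl-9-(2-methylpropanoyl)-3-(prop-1-en-2-yl)tricyclo[5.3.1.0(1,5)]undec-8-ene-10,11-dione | CC(C)C(=O)C1=C(O)[C@]2(C)C[C@H]3C(C)(C)[C@@H](C(C)=C)C[C@@]3(C1=O)C2=O | intermediate
8 | (1S,3S,5S,7S)-8-hydroxy-3-(2-hydroxypropan-2-yl)-4,4,7-trimethyl-9-(2-methylpropanoyl)tricyclo[5.3.1.0(1,5)]undec-8-ene-10,11-dione (CNP0267234.1) | CC(C)C(=O)C1=C(O)[C@]2(C)C[C@H]3C(C)(C)[C@@H](C(C)(C)O)C[C@@]3(C1=O)C2=O | target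

**Step count and risks**

Total step count: 5. Longest linear sequence: 5 steps.

Steps most likely to fail:

Step 3 (asymmetric dearomatising prenylation). What may go wrong: weak discrimination between the two faces of the flat phenoxide by the chiral catalyst (low enantiomeric purity), together with alkylation at the prenyl-bearing ring carbon or a second alkylation of the product. The fallback sets out from 3 and comes back at 4. Compound 3 would be alkylated without a catalyst, with prenyl bromide and NaOMe in MeOH at 0 °C (the classical base-mediated C-alkylation of an acylphloroglucinol anion at a substituted ring carbon), to give the racemic dienone F1. This strong vinylogous acid would be resolved with 1-phenylethylamine of the appropriate handedness: fractional crystallisation from ethyl acetate/heptane should deliver the less soluble diastereomer, the 1-phenylethylammonium salt of 4 F2. Partition between dilute HCl and ethyl acetate then sets 4 free.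

Step 4 (key step). What may go wrong: poor facial selectivity in the second ring closure, so that the C3 epimer of 7 forms in a comparable amount and the two isopropenyl compounds are hard to separate. The fallback sets out from 7, carried on as the unseparated mixture with its C3 epimer, and comes back at 8. Lemieux–Johnson cleavage (OsO4 cat., NaIO4, 2,6-lutidine, dioxane/water) of the isopropenyl group, the only electron-rich unconjugated alkene, should give the methyl ketone as a mixture of C3 epimers F3. C3 is now alpha to a ketone, and DBU in toluene at 60 °C should equilibrate it towards the (3S) methyl ketone F4, in which the acetyl group lies on the face of ring C away from the endo hydrogen at C5; recovered minor epimer goes back through the same equilibration. MeMgBr with CeCl3 in THF at −78 °C should then add to the methyl ketone only (the acidic enol is masked as its magnesium enolate and the C11 ketone is shielded by two quaternary carbons) and give 8 directly, so that step 5 is not needed.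

Step 2 (mono-C-prenylation). What may go wrong: over-alkylation and O-alkylation, because the product phenoxide is as nucleophilic as the starting one. The fallback sets out from 2 and comes back at 3. Palladium-catalysed O-alkylation of the free, non-chelated hydroxyl para to the acyl group with tert-butyl 2-methylbut-3-en-2-yl carbonate (Pd(PPh3)4 cat., THF, 0 °C) should give the 1,1-dimethylallyl aryl ether F5. Heating in toluene at 110 °C (aromatic Claisen rearrangement) should move the allyl unit, with inversion of its ends, to the only unsubstituted ortho carbon and give 3 after tautomerisation.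

**Further compounds**

F1 | step 3 | racemic 3,5-dihydroxy-6-methyl-2,6-bis(3-methylbut-2-en-1-yl)-4-(2-methylpropanoyl)cyclohexa-2,4-dien-1-one | CC(C)C(=O)C1=C(O)C(C)(CC=C(C)C)C(=O)C(CC=C(C)C)=C1O
F2 | step 3 | 1-phenylethylammonium salt of 4 (one enantiomer of the amine, its stereocentre left unspecified in the SMILES) | CC(C)C(=O)C1=C([O-])[C@](C)(CC=C(C)C)C(=O)C(CC=C(C)C)=C1O.CC([NH3+])c1ccccc1
F3 | step 4 | (1S,5S,7S)-3-acetyl-8-hydroxy-4,4,7-trimethyl-9-(2-methylpropanoyl)tricyclo[5.3.1.0(1,5)]undec-8-ene-10,11-dione, mixture of C3 epimers | CC(C)C(=O)C1=C(O)[C@]2(C)C[C@H]3C(C)(C)C(C(C)=O)C[C@@]3(C1=O)C2=O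
F4 | step 4 | (1S,3S,5S,7S)-3-acetyl-8-hydroxy-4,4,7-trimethyl-9-(2-methylpropanoyl)tricyclo[5.3.1.0(1,5)]undec-8-ene-10,11-dione | CC(C)C(=O)C1=C(O)[C@]2(C)C[C@H]3C(C)(C)[C@@H](C(C)=O)C[C@@]3(C1=O)C2=O
F5 | step 2 | 1-{2,6-dihydroxy-3-methyl-4-[(2-methylbut-3-en-2-yl)oxy]phenyl}-2-methylpropan-1-one | CC(C)C(=O)c1c(O)cc(OC(C)(C)C=C)c(C)c1O
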